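The upper pyran ring (ring C) is cut at C2–C3 and C4–C4a. A chiral-acid-catalysed oxa-Povarov annulation joins an O-aryl oxocarbenium ion, released from an aryloxymethyl pivalate that holds ring A, O1 and C2, with the C3=C4 double bond of an (E)-stilbene that already carries the complete (3R)-isoflavan. One operation builds ring C, both bonds and the trans C3/C4 pair. The step exploits the doubly benzylic C4: a cation there is stabilised by ring D (ortho-methoxy, para-oxygen), which fixes the regiochemistry, and is captured by the ring A carbon ortho to O1. The lower isoflavan comes from ketone α-arylation and transfer hydrogenation with dynamic kinetic resolution.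

Key step: step 11

Remark on the chemistry: ring A/ring C = benzo and pyran rings of the upper chroman, ring B = its 3-aryl group, ring D = the aryl group on C4 (also the 3-aryl group of the lower chroman); it is assumed that a short screen identifies the enantiomer of the chiral acid that gives the (3R,4S) series, both enantiomers being accessible.

Step 1
Reactants: 1 7-hydroxychroman-4-one
Product: 2 4-oxochroman-7-yl pivalate
Conditions: PivCl, Et3N, DMAP (cat.), CH2Cl2, 0 °C to rt
Reagents that add atoms: pivaloyl chloride CC(C)(C)C(=O)Cl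
Why: DMAP-catalysed acylation of the phenol should be clean, and the pivalate later keeps this benzo ring unreactive towards electrophiles.

Step 2
Reactants: 3 2-bromo-5-methoxyphenol
Product: 4 (2-bromo-5-methoxyphenoxy)(tert-butyl)dimethylsilane
Conditions: TBSCl, imidazole, DMF, rt
Reagents that add atoms: tert-butyldimethylsilyl chloride CC(C)(C)[Si](C)(C)Cl
Why: Silylation of the phenol gives an ether that tolerates weak base, hydrogenation and acid while leaving the oxygen an electron donor for ring D.

Step 3
Reactants: 2 4-oxochroman-7-yl pivalate; 4 (2-bromo-5-methoxyphenoxy)(tert-butyl)dimethylsilane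
Product: 5 rac-3-[2-(tert-butyldimethylsilyloxy)-4-methoxyphenyl]-4-oxochroman-7-yl pivalate
Conditions: Pd2(dba)3 (2 mol%), XPhos (8 mol%), K3PO4, toluene, 90 °C
Reagents that add atoms: none
Why: Palladium-catalysed α-arylation of the ketone enolate should form the C3–aryl bond under a phosphate base that spares the pivalate and the silyl ether, the bulky ortho substituent disfavouring a second arylation, and the new C3 centre is left racemic for step 4.

Step 4
Reactants: 5 rac-3-[2-(tert-butyldimethylsilyloxy)-4-methoxyphenyl]-4-oxochroman-7-yl pivalate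
Product: 6 (3R,4R)-3-[2-(tert-butyldimethylsilyloxy)-4-methoxyphenyl]-4-hydroxychroman-7-yl pivalate (cis)
Conditions: RuCl[(R,R)-TsDPEN](p-cymene) (2 mol%), HCO2H/Et3N (5:2), EtOAc, 40 °C
Reagents that add atoms: none
Why: In this Noyori-type asymmetric transfer hydrogenation with dynamic kinetic resolution the α-aryl ketone racemises through its enol under Et3N while the (R,R)-catalyst reduces the (3R)-enantiomer with hydride arriving at C4 anti to the C3 aryl group, so the catalyst sets both C3 (R) and C4 (R, cis), the sense following the known (R,R)-to-(R)-carbinol preference for benzo-fused ketones.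

Step 5
Reactants: 6 (3R,4R)-3-[2-(tert-butyldimethylsilyloxy)-4-methoxyphenyl]-4-hydroxychroman-7-yl pivalate
Product: 7 (3R)-3-[2-(tert-butyldimethylsilyloxy)-4-methoxyphenyl]chroman-7-yl pivalate
Conditions: H2 (1 atm), Pd/C (10%), EtOAc/AcOH, rt
Reagents that add atoms: none
Why: Hydrogenolysis of the benzylic C4–O bond on palladium removes the hydroxyl without touching C3, the aryl silyl ether or the pivalate.

Step 6
Reactants: 7 (3R)-3-[2-(tert-butyldimethylsilyloxy)-4-methoxyphenyl]chroman-7-yl pivalate
Product: 8 (3R)-3-[5-bromo-2-(tert-butyldimethylsilyloxy)-4-methoxyphenyl]chroman-7-yl pivalate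
Conditions: NBS, MeCN, 0 °C
Reagents that add atoms: N-bromosuccinimide O=C1CCC(=O)N1Br
Why: Electrophilic aromatic bromination should go to C5 of ring D, the only unhindered position para to the silyloxy and ortho to the methoxy group, while the pivalate keeps the benzo ring of the chroman unreactive.

Step 7
Reactants: 9 2-hydroxy-4-methoxybenzaldehyde; 10 methyltriphenylphosphonium bromide
Product: 11 5-methoxy-2-vinylphenol
Conditions: KOtBu (2.5 equiv), THF, 0 °C to rt
Reagents that add atoms: none
Why: Wittig methylenation of the aldehyde with the non-stabilised ylide, the excess base covering the phenol, should give the styrene.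

Step 8
Reactants: 11 5-methoxy-2-vinylphenol
Product: 12 5-methoxy-2-vinylphenyl pivalate
Conditions: PivCl, Et3N, DMAP (cat.), CH2Cl2, 0 °C
Reagents that add atoms: pivaloyl chloride CC(C)(C)C(=O)Cl
Why: Acylation of the phenol stabilises the vinylphenol and lowers the donor strength of ring B, which later directs the regiochemistry of the key step.

Step 9
Reactants: 8 (3R)-3-[5-bromo-2-(tert-butyldimethylsilyloxy)-4-methoxyphenyl]chroman-7-yl pivalate; 12 5-methoxy-2-vinylphenyl pivalate
Product: 13 (3R)-3-{2-(tert-butyldimethylsilyloxy)-4-methoxy-5-[(E)-2-(4-methoxy-2-(pivaloyloxy)phenyl)ethenyl]phenyl}chroman-7-yl pivalate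
Conditions: Pd2(dba)3 (2.5 mol%), [HP(tBu)3]BF4 (10 mol%), Cy2NMe, 1,4-dioxane, 70 °C
Reagents that add atoms: none
Why: In this Mizoroki–Heck reaction, oxidative addition of the electron-rich aryl bromide to the zerovalent palladium–P(tBu)3 catalyst, syn-insertion at the terminal carbon of the styrene and syn-β-hydride elimination should give the E-stilbene, the amine base sparing esters and silyl ether.

Step 10
Reactants: 14 3-hydroxyphenyl benzoate; 15 chloromethyl pivalate
Product: 16 3-[(pivaloyloxy)methoxy]phenyl benzoate
Conditions: K2CO3, DMF, rt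
Reagents that add atoms: none
Why: Williamson-type O-alkylation of the phenoxide with the chloromethyl ester gives the aryloxymethyl ester whose pivalate is the leaving group for the oxocarbenium ion.

Step 11
Reactants: 13 (3R)-3-{2-(tert-butyldimethylsilyloxy)-4-methoxy-5-[(E)-2-(4-methoxy-2-(pivaloyloxy)phenyl)ethenyl]phenyl}chroman-7-yl pivalate; 16 3-[(pivaloyloxy)methoxy]phenyl benzoate
Product: 19 (3R,4S)-3-[4-methoxy-2-(pivaloyloxy)phenyl]-4-{4-(tert-butyldimethylsilyloxy)-2-methoxy-5-[(3R)-7-(pivaloyloxy)chroman-3-yl]phenyl}chroman-7-yl benzoate, via O-aryl oxocarbenium ion 17 (not isolated), via C4 benzylic cation 18 (not isolated)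
Conditions: chiral imidodiphosphorimidate Brønsted acid (IDPi, BINOL-derived, 5 mol%), 16 (1.5 equiv, slow addition), 5 Å MS, CHCl3, −40 °C
Reagents that add atoms: none
Why: Proposed new method: the strong chiral acid ionises the pivaloyloxymethyl ether 16 to the O-aryl oxocarbenium ion 17 (ion pair with the chiral anion), which adds through its CH2 carbon to the stilbene carbon that bears ring B, the only regiochemistry that places the cation 18 next to the ortho-methoxy, para-silyloxy ring D instead of next to the ester-deactivated ring B, and 18 is then closed by Friedel–Crafts attack of the ring A carbon ortho to the ether oxygen and para to the benzoate. The closest known reaction type is the oxa-Povarov reaction (formal inverse-demand [4+2] of O-aryl oxocarbenium ions with styrenes under SnCl4), together with confined-acid-catalysed enantioselective additions of formaldehyde-derived oxocarbenium ions to styrenes; what is new is enantiofacial control of this annulation by a chiral counteranion on a stilbene. Ring C closes as a stepwise cationic [4+2] annulation whose second bond is a six-membered ring closure (6-exo-trig at the quinoid cation, endo to the arene π bond). C3 (R) is set by the catalyst, which selects the alkene face in the first bond formation, because the stereocentre of the lower chroman is too remote to help or hinder, and C4 (S) follows from the E geometry of the alkene and the diequatorial trans closure. The step needs regio-, site- and chemoselectivity: the pivalate on ring B steers the regiochemistry, the benzoate on ring A and the pivalate on the lower chroman keep those arenes from intercepting 17, and closure para to the benzoate is favoured over the crowded position between the two oxygens.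

Step 12
Reactants: 19 (3R,4S)-3-[4-methoxy-2-(pivaloyloxy)phenyl]-4-{4-(tert-butyldimethylsilyloxy)-2-methoxy-5-[(3R)-7-(pivaloyloxy)chroman-3-yl]phenyl}chroman-7-yl benzoate
Product: 20 (3R,4S)-3-(2-hydroxy-4-methoxyphenyl)-4-{4-hydroxy-5-[(3R)-7-hydroxychroman-3-yl]-2-methoxyphenyl}chroman-7-ol (CNP0152030.2)
Conditions: NaOMe (8 equiv), degassed MeOH/THF, 0 to 40 °C; then AcOH
Reagents that add atoms: none
Why: Zemplén-type transesterification with methoxide should cleave the two pivalates and the benzoate while methoxide attack at silicon cleaves the aryl silyl ether, none of the three stereocentres being acidic under these conditions.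

Compound list
1 | 7-hydroxychroman-4-one | O=C1CCOc2cc(O)ccc12 | starting material
2 | 4-oxochroman-7-yl pivalate | O=C1CCOc2cc(OC(=O)C(C)(C)C)ccc12 | intermediate
3 | 2-bromo-5-methoxyphenol | COc1ccc(Br)c(O)c1 | starting material
4 | (2-bromo-5-methoxyphenoxy)(tert-butyl)dimethylsilane | COc1ccc(Br)c(O[Si](C)(C)C(C)(C)C)c1 | intermediate
5 | rac-3-[2-(tert-butyldimethylsilyloxy)-4-methoxyphenyl]-4-oxochroman-7-yl pivalate | COc1ccc(C2COc3cc(OC(=O)C(C)(C)C)ccc3C2=O)c(O[Si](C)(C)C(C)(C)C)c1 | intermediate
6 | (3R,4R)-3-[2-(tert-butyldimethylsilyloxy)-4-methoxyphenyl]-4-hydroxychroman-7-yl pivalate | COc1ccc([C@@H]2COc3cc(OC(=O)C(C)(C)C)ccc3[C@@H]2O)c(O[Si](C)(C)C(C)(C)C)c1 | intermediate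
7 | (3R)-3-[2-(tert-butyldimethylsilyloxy)-4-methoxyphenyl]chroman-7-yl pivalate | COc1ccc([C@@H]2COc3cc(OC(=O)C(C)(C)C)ccc3C2)c(O[Si](C)(C)C(C)(C)C)c1 | intermediate
8 | (3R)-3-[5-bromo-2-(tert-butyldimethylsilyloxy)-4-methoxyphenyl]chroman-7-yl pivalate | COc1cc(O[Si](C)(C)C(C)(C)C)c([C@@H]2COc3cc(OC(=O)C(C)(C)C)ccc3C2)cc1Br | intermediate
9 | 2-hydroxy-4-methoxybenzaldehyde | COc1ccc(C=O)c(O)c1 | starting material
10 | methyltriphenylphosphonium bromide | C[P+](c1ccccc1)(c1ccccc1)c1ccccc1.[Br-] | starting material
11 | 5-methoxy-2-vinylphenol | COc1ccc(C=C)c(O)c1 | intermediate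
12 | 5-methoxy-2-vinylphenyl pivalate | COc1ccc(C=C)c(OC(=O)C(C)(C)C)c1 | intermediate
13 | (3R)-3-{2-(tert-butyldimethylsilyloxy)-4-methoxy-5-[(E)-2-(4-methoxy-2-(pivaloyloxy)phenyl)ethenyl]phenyl}chroman-7-yl pivalate | COc1ccc(/C=C/c2cc([C@@H]3COc4cc(OC(=O)C(C)(C)C)ccc4C3)c(O[Si](C)(C)C(C)(C)C)cc2OC)c(OC(=O)C(C)(C)C)c1 | intermediate
14 | 3-hydroxyphenyl benzoate (resorcinol monobenzoate) | O=C(Oc1cccc(O)c1)c1ccccc1 | starting material
15 | chloromethyl pivalate | CC(C)(C)C(=O)OCCl | starting material
16 | 3-[(pivaloyloxy)methoxy]phenyl benzoate | CC(C)(C)C(=O)OCOc1cccc(OC(=O)c2ccccc2)c1 | intermediate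
17 | [3-(benzoyloxy)phenyl](methylidene)oxonium, O-aryl oxocarbenium ion paired with the catalyst anion | C=[O+]c1cccc(OC(=O)c2ccccc2)c1 | intermediate
18 | C4 benzylic cation formed by C2–C3 bond formation, (3R) at the new centre | COc1ccc([C@H](COc2cccc(OC(=O)c3ccccc3)c2)[CH+]c2cc([C@@H]3COc4cc(OC(=O)C(C)(C)C)ccc4C3)c(O[Si](C)(C)C(C)(C)C)cc2OC)c(OC(=O)C(C)(C)C)c1 | intermediate
19 | (3R,4S)-3-[4-methoxy-2-(pivaloyloxy)phenyl]-4-{4-(tert-butyldimethylsilyloxy)-2-methoxy-5-[(3R)-7-(pivaloyloxy)chroman-3-yl]phenyl}chroman-7-yl benzoate | COc1ccc([C@@H]2COc3cc(OC(=O)c5ccccc5)ccc3[C@H]2c2cc([C@@H]3COc4cc(OC(=O)C(C)(C)C)ccc4C3)c(O[Si](C)(C)C(C)(C)C)cc2OC)c(OC(=O)C(C)(C)C)c1 | intermediate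
20 | (3R,4S)-3-(2-hydroxy-4-methoxyphenyl)-4-{4-hydroxy-5-[(3R)-7-hydroxychroman-3-yl]-2-methoxyphenyl}chroman-7-ol (CNP0152030.2) | COc1ccc([C@@H]2COc3cc(O)ccc3[C@H]2c2cc([C@@H]3COc4cc(O)ccc4C3)c(O)cc2OC)c(O)c1 | target

Total step count: 12
Longest linear sequence: 8 steps (steps 1, 3, 4, 5, 6, 9, 11 and 12, from 1 to 20)

Steps most likely to fail

1. Step 11. The chiral counteranion may discriminate the alkene faces poorly, so that the (3S,4R)-trans series forms alongside. The strong acid may also protonate the electron-rich stilbene and start its cationic dimerisation, or the oxocarbenium ion may add with the wrong regiochemistry. The fallback uses known chemistry and gives up the one-operation ring construction. It sets out from 6 and 7 and comes back at 20. Acid-promoted Friedel–Crafts coupling (BF3·OEt2, CH2Cl2, −40 °C) would ionise the C4 hydroxyl of 6 to the benzylic cation. This cation would be attacked by C5 of ring D of 7, the position brominated in step 6, anti to the C3 aryl group. This should give the trans tetra-protected dimer (3R,4S)-3-[2-(tert-butyldimethylsilyloxy)-4-methoxyphenyl]-4-{4-(tert-butyldimethylsilyloxy)-2-methoxy-5-[(3R)-7-(pivaloyloxy)chroman-3-yl]phenyl}chroman-7-yl pivalate F1, in which both C3 centres stem from the transfer hydrogenation of step 4. Treatment with NaOMe in MeOH/THF as in step 12 would then give 20.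

2. Step 3. The potassium enolate of the chromanone may open by retro-oxa-Michael elimination, the product may be arylated a second time at C3, and the ortho-silyloxy aryl bromide may couple slowly. The fallback replaces the base-generated enolate by a preformed enol silane, so that no Brønsted base is present. It sets out from 2 and comes back at 5. TMSOTf and Et3N (CH2Cl2, 0 °C) would convert 2 into the silyl enol ether 4-(trimethylsilyloxy)-2H-chromen-7-yl pivalate F2. This would be arylated with 4 through a tin enolate (Pd(OAc)2, P(tBu)3, Bu3SnF, CsF, toluene, 85 °C) to give 5.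

3. Step 5. Dehydration to the isoflav-3-ene on the palladium surface followed by hydrogenation from either face would erode the C3 configuration. The C–O hydrogenolysis may also be sluggish on the acyloxy-deactivated ring, and the acidic medium may remove the silyl group. The fallback is a Barton–McCombie radical deoxygenation, which sets out from 6 and comes back at 7. O-Phenyl chlorothionoformate with pyridine and DMAP (CH2Cl2, rt) would give the thionocarbonate O-{(3R,4R)-3-[2-(tert-butyldimethylsilyloxy)-4-methoxyphenyl]-7-(pivaloyloxy)chroman-4-yl} O-phenyl carbonothioate F3. Bu3SnH and AIBN (toluene, 90 °C) would then reduce it through the C4 benzylic radical to 7 without involving C3.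

Further compounds
F1 | step 11 | (3R,4S)-3-[2-(tert-butyldimethylsilyloxy)-4-methoxyphenyl]-4-{4-(tert-butyldimethylsilyloxy)-2-methoxy-5-[(3R)-7-(pivaloyloxy)chroman-3-yl]phenyl}chroman-7-yl pivalate | COc1ccc([C@@H]2COc3cc(OC(=O)C(C)(C)C)ccc3[C@H]2c2cc([C@@H]3COc4cc(OC(=O)C(C)(C)C)ccc4C3)c(O[Si](C)(C)C(C)(C)C)cc2OC)c(O[Si](C)(C)C(C)(C)C)c1
F2 | step 3 | 4-(trimethylsilyloxy)-2H-chromen-7-yl pivalate | C[Si](C)(C)OC1=CCOc2cc(OC(=O)C(C)(C)C)ccc12
F3 | step 5 | O-{(3R,4R)-3-[2-(tert-butyldimethylsilyloxy)-4-methoxyphenyl]-7-(pivaloyloxy)chroman-4-yl} O-phenyl carbonothioate | COc1ccc([C@@H]2COc3cc(OC(=O)C(C)(C)C)ccc3[C@@H]2OC(=S)Oc2ccccc2)c(O[Si](C)(C)C(C)(C)C)c1
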